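I could not see the reagent in the reaction phase, since no run measured it. So I looked for a quantity in which it cancels.

| flask | starting material | reagent in the second phase | protic impurity | remark | time | volume of the second phase over the first |
|---|---|---|---|---|---|---|
| noon | 0.25 M | 0.75 M | 0.050 M | run made earlier |  |  |
| autumn | 0.38 M | 0.75 M | 0.050 M | run made earlier |  |  |
| flask | 0.50 M | 0.750 M | 0.0500 M |  | 6.0 min | 0.25 |

| run | time / min | target / % | starting material / % |
|---|---|---|---|
| noon | 0.500 | 0.1 | 94.9 |
| noon | 1.00 | 0 | 91.5 |
| noon | 1.50 | 1.6 | 87.4 |
| noon | 2.50 | 5.5 | 79.5 |
| noon | 4.00 | 13.4 | 72.4 |
| noon | 8.00 | 24.3 | 53.1 |
| autumn | 0.500 | 0.9 | 96.8 |
| autumn | 1.00 | 0.9 | 94.1 |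
| autumn | 1.50 | 3.7 | 90.7 |
| autumn | 2.50 | 5.2 | 84.4 |
| autumn | 4.00 | 12.1 | 75.9 |
| autumn | 8.00 | 24.1 | 58.6 |

(readings scatter by 1 percentage point)

1. amount of target at 6.0 min, in percent of the starting material charged
2. the change that raises the amount of target at 6.0 min, in percent of the starting material charged most ("none" if none brings more than 2 percentage points) (grey / amber / none)
3. amount of target at 6.0 min, in percent of the starting material charged, after amber

- in the second phase: reagent in the second phase; everything else is in the first
- charges count per volume of the first phase; a concentration in a rate is the amount of a species over the volume of its own phase; every rate counts per litre of the first phase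
- steps that have been proposed: reagent in the reaction phase + target -> over-reacted product; reagent in the reaction phase <-> reagent in the second phase; starting material + reagent in the reaction phase -> target; starting material + protic impurity -> quenched substrate
- the earlier runs hold the two phases in the same ratio of volumes as the flask asked about

- grey: doubling the amount of reagent in the second phase, all else as stated
- amber: doubling the transfer coefficient of the reagent in the second phase, all else as stated

Making target and over-reacting it each use the reagent in the reaction phase, once. I therefore divided the rate of over-reaction by the rate of making target, and reagent and time dropped out. What stayed was target over starting material, times one constant.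

To read that constant I needed the over-reacted product, which no run shows. At 8.00 min I took the charge, removed starting material and target, and removed the impurity's share, counted one for one. That left 2.60% in noon and 4.14% in autumn, both within reach of the scatter. I took the ratio's mean over a run as 0.5 of its last value. Pooled, this gave 0.643, my selectivity factor: over-reaction rate over target rate, per unit of target over starting material.

The asked time lies halfway between the last two readings. The mean of those readings in both runs gave 18.5%.

The weak link was the step up to 0.50 M. The factor works in percentages, so I carried it over unchanged. I put the impurity's share in the flask at 10.0%, which left about 71.5% starting material. By my reckoning the flask then made target about 6.01 times faster than it used it, and I estimated the loss at 1.54%. I kept 18.5%. I ranked neither change, since reagent had cancelled.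

The forecast gave 17.5%, grey as best and 23% after amber, on the ground “Percent yield is nearly the same at both loadings”.

The flask gave 19.2%, with grey best, gaining 12 percentage points against 3.2 points for amber, and 22.4% after amber.

    reagent in the reaction phase + target → over-reacted product (k = 9.80 × 10⁻⁴ /M/s)
    reagent in the reaction phase ⇌ reagent in the second phase, rate k2*([reagent in the reaction phase] - [reagent in the second phase]/K2) per volume of the first phase (partition coefficient = 0.670, kL = 0.00120 /s)
    starting material + reagent in the reaction phase → target (k = 0.00180 /M/s)
    starting material + protic impurity → quenched substrate (k = 0.0270 /M/s)

At 6.00 min the flask made target 6.65 times faster than it used it up, and my factor on its simulated amounts gives 5.63. At 25 min the same flask held 30.2% starting material and 42.7% target, so the factor gives 1.10. At 60.0 min target in that flask stood lower, at 40.5%.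

The earlier runs and the new flask come from a simulation for an exercise, noise included.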